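**Plan**

1. Numbering used below: decalin (ring C = cyclohexene, ring D = gem‑dimethyl ring) C1 (carries the bridge), C2(Me)=C3, C4, C4a, C5 (carbinol), C6, C7, C8 (CMe2), C8a; bridge C1′ (on C1) and C2′; 1‑benzoxepine (ring A = oxepane, ring B = cyclohexane) O1, C2 (CMe2), C3 (CHOH), C4, C5, C5a, C6 (carries C2′), C7 (carbinol), C8, C9, C9a.
2. First cut: the C1–C1′ bond. C1 is allylic to the C2=C3 bond of ring C, so C1′–C1–C2(Me)=C3 becomes a γ,δ‑unsaturated acid once a disposable CO2H sits on C1′. The bond is therefore made by an Ireland–Claisen shift of the C3–O allylic ester 22 (alkene then at C1=C2), which joins the halves, moves the alkene to C2=C3 and sets C1 from C3.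
3. Second cut (rings C and D): both rings are closed at once by a catalytic asymmetric intramolecular Diels–Alder reaction of silyloxy‑trienone 7, made from 4,4‑dimethylcyclohexanone. It sets C3–O, C4a and C8a all‑cis. C5 stays sp2 (ketone, then exocyclic CH2) until after the union.
4. Third cut (rings A and B): Shi diepoxidation of farnesyl acetate and a two‑carbon extension, then one Lewis‑acid cascade that closes the oxepane, the cyclohexane and a δ‑lactone (masked acid plus masked C7 alcohol).
5. Forward order: 1→10 (decalin alcohol), 11→21 (benzoxepine acid), esterification, Claisen shift, radical decarboxylation, hydration of the C5 methylene, desilylation.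
6. Stereochemistry: two catalyst‑controlled steps (6 and 9); C5a, C6, C7, C9a are relayed from the epoxides in step 13, C1 from C3 in step 16, and C5 from the cis‑decalin shape in step 18.

Key step: step 16

Assumption: in step 6 the oxazaborolidinium catalyst is taken to be the enantiomer that shields the Si face of the enone α‑carbon.

**Route**

Step 1
Reactants: 1 4,4‑dimethylcyclohexanone
Product: 2 5,5‑dimethyloxepan‑2‑one
Conditions: mCPBA, CH2Cl2, 0 °C to rt
Reagents that add atoms: mCPBA (3‑chloroperoxybenzoic acid), OOC(=O)c1cccc(Cl)c1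
Why: Baeyer–Villiger oxidation of a symmetrical ketone can give only one lactone, and it differentiates the two chain ends (acyl carbon three bonds, O–CH2 two bonds from the quaternary carbon) as ring D later needs.

Step 2
Reactants: 2 5,5‑dimethyloxepan‑2‑one
Product: 3 6‑hydroxy‑N‑methoxy‑N,4,4‑trimethylhexanamide
Conditions: MeNH(OMe)·HCl, i‑PrMgCl, THF, −20 to 0 °C; aq. NH4Cl
Reagents that add atoms: N,O‑dimethylhydroxylamine hydrochloride, CNOC.Cl
Why: Aminolysis of the lactone by the magnesium amide (Weinreb amide formation) stores the acyl end as a ketone precursor and frees the primary alcohol.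

Step 3
Reactants: 3 hydroxy Weinreb amide
Product: 4 N‑methoxy‑N,4,4‑trimethyl‑6‑oxohexanamide
Conditions: TEMPO (cat.), PhI(OAc)2, CH2Cl2, rt
Reagents that add atoms: none
Why: Nitroxyl‑catalysed oxidation stops at the aldehyde and leaves the amide untouched.

Step 4
Reactants: 4 aldehyde
Product: 5 (6E)‑N‑methoxy‑N,4,4,7‑tetramethyl‑8‑oxooct‑6‑enamide
Conditions: Ph3P=C(Me)CHO, toluene, 90 °C
Reagents that add atoms: 2‑(triphenylphosphoranylidene)propanal, CC(C=O)=P(c1ccccc1)(c1ccccc1)c1ccccc1
Why: Wittig olefination with the stabilised formyl ylide is E‑selective and gives the 2‑methyl enal.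

Step 5
Reactants: 5 enal
Product: 6 (5E,7E)‑silyl dienol ether
Conditions: t‑BuMe2SiOTf, Et3N, Et2O, 0 °C to rt
Reagents that add atoms: tert‑butyldimethylsilyl trifluoromethanesulfonate, CC(C)(C)[Si](C)(C)OS(=O)(=O)C(F)(F)F
Why: Soft γ‑enolisation of the s‑trans enal (silyl dienol ether formation) should place the oxygen trans to the diene C3 (1E), and the new alkene next to the quaternary carbon should be E for steric reasons.

Step 6
Reactants: 6 silyl dienol ether
Product: 8 cis‑fused silyloxy octalone (4aR,7R,8aS), via trienone 7 (not isolated)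
Conditions: CH2=CHMgBr, THF, −78 to −30 °C; cold aq. NH4Cl, cold extraction; then B‑(o‑tolyl)oxazaborolidine from α,α‑diphenylprolinol, protonated with HNTf2 (20 mol %, catalyst antipode chosen to give (4aR,7R,8aS)‑8), CH2Cl2, −78 °C
Reagents that add atoms: vinylmagnesium bromide, C=C[Mg]Br
Why: Weinreb ketone synthesis gives the vinyl ketone, whose catalysed type 1 intramolecular Diels–Alder reaction closes rings C and D through the endo transition state with the tether ketone under the diene (cis fusion), while the E,E‑diene puts the silyloxy group cis to both ring‑fusion bonds and the boron‑bound catalyst leaves only the Re face of the enone α‑carbon open, which fixes the absolute configuration of all three new stereocentres.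

Step 7
Reactants: 8 silyloxy octalone
Product: 9 exocyclic methylene silyl ether
Conditions: Ph3PCH3Br, KN(SiMe3)2, THF, 0 °C to rt
Reagents that add atoms: methyltriphenylphosphonium bromide, C[P+](c1ccccc1)(c1ccccc1)c1ccccc1.[Br-]
Why: Wittig methylenation with the preformed ylide at low temperature should add faster than it enolises the ketone toward the ring‑fusion carbon, so the cis fusion is kept and C5 stays sp2.

Step 8
Reactants: 9 methylene silyl ether
Product: 10 (2R,4aR,8aS)‑allylic alcohol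
Conditions: Bu4NF, THF, rt
Reagents that add atoms: none
Why: Fluoride cleaves the silyl ether and leaves the carbinol configuration and both alkenes unchanged.

Step 9
Reactants: 11 (2E,6E)‑farnesyl acetate
Product: 12 (6S,7S,10S)‑diepoxy acetate
Conditions: L‑fructose‑derived Shi ketone (1,2:4,5‑di‑O‑isopropylidene‑β‑L‑erythro‑2,3‑hexodiulo‑2,6‑pyranose, 0.5 equiv), KHSO5 (as 2KHSO5·KHSO4·K2SO4), K2CO3, Bu4NHSO4, aq. Na2B4O7 buffer, MeCN/CH2(OMe)2, 0 °C
Reagents that add atoms: potassium peroxymonosulfate, [K+].[O-]S(=O)(=O)OO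
Why: Shi asymmetric epoxidation attacks the two electron‑rich trisubstituted alkenes from the same enantioface through the spiro dioxirane transition state, while the alkene next to the acetoxymethyl group is deactivated and survives.

Step 10
Reactants: 12 diepoxy acetate
Product: 13 diepoxy farnesol
Conditions: K2CO3 (cat.), MeOH, 0 °C to rt
Reagents that add atoms: none
Why: Base‑catalysed transesterification removes the acetate, and the epoxides are inert to methoxide at this temperature.

Step 11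
Reactants: 13 diepoxy farnesol
Product: 15 diepoxy farnesyl bromide, via mesylate 14 (not isolated)
Conditions: MeSO2Cl, Et3N, THF, −40 °C; then LiBr, THF, 0 °C
Reagents that add atoms: lithium bromide, [Li+].[Br-]
Why: Mesylation and SN2 displacement by bromide give the primary allylic bromide with the alkene geometry kept, under conditions that spare the epoxides.

Step 12
Reactants: 15 diepoxy farnesyl bromide
Product: 16 tert‑butyl diepoxy ester
Conditions: t‑BuOAc, LiN(i‑Pr)2, THF, −78 °C; then 15, DMPU, −78 to −20 °C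
Reagents that add atoms: tert‑butyl acetate, CC(=O)OC(C)(C)C
Why: SN2 alkylation of the ester enolate at the primary allylic carbon adds C1′ and the disposable carboxyl carbon without touching the epoxides.

Step 13
Reactants: 16 tert‑butyl diepoxy ester
Product: 18 tricyclic hydroxy δ‑lactone, via trimethylsilyl ether 17 (not isolated)
Conditions: Me3SiOTf, 2,6‑di‑tert‑butyl‑4‑methylpyridine, CH2Cl2, −78 °C; then aq. citric acid, THF, rt
Reagents that add atoms: none
Why: Epoxide‑opening cascade (oxacyclisation, cation–olefin cyclisation, lactonisation) in which the silyl‑activated terminal epoxide is opened at its tertiary carbon by the inner epoxide oxygen (ring A), the (E)‑alkene opens the resulting epoxonium ion at its tertiary carbon with inversion through a chair (ring B), and the tert‑butyl ester carbonyl captures the tertiary cation equatorially with loss of isobutene, so that C3, C5a and C9a come from the epoxides and C6 and C7 from the alkene geometry.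

Step 14
Reactants: 18 tricyclic hydroxy δ‑lactone
Product: 21 bis(triethylsilyl) acid, via potassium carboxylate 19 (not isolated), via triethylsilyl ester 20 (not isolated)
Conditions: KOH, MeOH/H2O, 60 °C; evaporate and dry; Et3SiOTf, 2,6‑lutidine, CH2Cl2, 0 °C; then K2CO3 (cat.), MeOH/H2O, 0 °C, pH 5 buffer
Reagents that add atoms: potassium hydroxide, [K+].[OH-]; triethylsilyl trifluoromethanesulfonate, CC[Si](CC)(CC)OS(=O)(=O)C(F)(F)F
Why: Saponification opens the lactone, exhaustive silylation caps both hydroxyls so that the δ‑hydroxy acid cannot close again, and the labile silyl ester alone is hydrolysed, with no stereocentre touched.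

Step 15
Reactants: 10 allylic alcohol; 21 bis(triethylsilyl) acid
Product: 22 allylic ester
Conditions: DCC, DMAP, CH2Cl2, 0 °C to rt
Reagents that add atoms: none
Why: Steglich esterification joins the two halves through the temporary ester tether with retention at the carbinol carbon (the later C3).

Step 16
Reactants: 22 allylic ester
Product: 25 rearranged acid (both C1′ epimers), via silyl ketene acetal 23 (not isolated), via trimethylsilyl ester 24 (not isolated)
Conditions: LiN(i‑Pr)2, Me3SiCl/Et3N, THF, −78 °C; warm to rt, then 65 °C; aq. citric acid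
Reagents that add atoms: none
Why: Deprotonation at C1′ and O‑silylation give silyl ketene acetal 23, which undergoes a concerted suprafacial [3,3]‑sigmatropic shift across the C3–C2(Me)=C1 allyl unit of ring C, so that the C3–O bond breaks as the C1–C1′ bond forms and the alkene moves to C2=C3. The closest known reaction type is the Ireland–Claisen rearrangement of 2‑cyclohexenyl esters. No ring is closed in this step. The new stereocentre C1 is controlled by the C3 carbinol stereocentre (1,3‑chirality transfer): the bond forms on the face from which the oxygen leaves, which is the face that carries both ring‑fusion bonds, and this gives the all‑cis C1/C8a/C4a array that an external reagent would avoid; the C1′ stereocentre forms as a mixture and is deleted in step 17. The selectivity needed is bond formation at the crowded face of a hindered carbon, and it is secured by intramolecular delivery through the ester tether and by keeping C5 as an sp2 methylene, so that the axial C4a–C5 bond beside the forming bond carries no axial methyl group.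

Step 17
Reactants: 25 rearranged acid
Product: 27 decarboxylated bis(triethylsilyl) ether, via thiohydroxamate ester 26 (not isolated)
Conditions: 1‑hydroxypyridine‑2(1H)‑thione, DCC, DMAP (cat.), CH2Cl2, rt, dark; then t‑BuSH (excess), toluene, hν (tungsten lamp), rt
Reagents that add atoms: none
Why: Barton radical decarboxylation removes the tether carbon, and the secondary C1′ radical is reduced by the thiol, used in excess so that hydrogen transfer outruns cyclisation onto the C5 methylene.

Step 18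
Reactants: 27 decarboxylated bis(triethylsilyl) ether
Product: 29 tertiary alcohol, via organomercurial 28 (not isolated)
Conditions: Hg(OAc)2, THF/H2O, rt; then NaBH4, aq. NaOH, 0 °C
Reagents that add atoms: water, O
Why: Oxymercuration–demercuration hydrates the 1,1‑disubstituted exocyclic alkene in preference to the hindered trisubstituted ring alkene (the limonene to α‑terpineol selectivity), and water should open the mercurinium ion at C5 from the face away from the ring C bonds at C4a and C8a, putting the hydroxyl cis to H‑4a.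

Step 19
Reactants: 29 tertiary alcohol
Product: 30 target
Conditions: Bu4NF, THF, 50 °C
Reagents that add atoms: none
Why: Fluoride removes both triethylsilyl ethers with no change at any stereocentre.

**Compound list**

1 | 4,4‑dimethylcyclohexanone | CC1(C)CCC(=O)CC1 | starting material
2 | 5,5‑dimethyloxepan‑2‑one | O=C1CCC(C)(C)CCO1 | intermediate
3 | 6‑hydroxy‑N‑methoxy‑N,4,4‑trimethylhexanamide | CON(C)C(=O)CCC(C)(C)CCO | intermediate
4 | N‑methoxy‑N,4,4‑trimethyl‑6‑oxohexanamide | CON(C)C(=O)CCC(C)(C)CC=O | intermediate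
5 | (6E)‑N‑methoxy‑N,4,4,7‑tetramethyl‑8‑oxooct‑6‑enamide | CON(C)C(=O)CCC(C)(C)C/C=C(\C)C=O | intermediate
6 | (5E,7E)‑8‑[tert‑butyl(dimethyl)silyl]oxy‑N‑methoxy‑N,4,4,7‑tetramethylocta‑5,7‑dienamide | CON(C)C(=O)CCC(C)(C)/C=C/C(C)=C/O[Si](C)(C)C(C)(C)C | intermediate
7 | (7E,9E)‑10‑[tert‑butyl(dimethyl)silyl]oxy‑6,6,9‑trimethyldeca‑1,7,9‑trien‑3‑one | C=CC(=O)CCC(C)(C)/C=C/C(C)=C/O[Si](C)(C)C(C)(C)C | intermediate (not isolated)
8 | (4aR,7R,8aS)‑7‑[tert‑butyl(dimethyl)silyl]oxy‑4,4,6‑trimethyl‑3,4,4a,7,8,8a‑hexahydronaphthalen‑1(2H)‑one (cis‑fused; silyloxy group on the face opposite to both ring‑fusion hydrogens) | O=C1CCC(C)(C)[C@@H]2C=C(C)[C@H](O[Si](C)(C)C(C)(C)C)C[C@H]12 | intermediate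
9 | tert‑butyl(dimethyl){[(2R,4aR,8aS)‑3,5,5‑trimethyl‑8‑methylidene‑1,2,4a,5,6,7,8,8a‑octahydronaphthalen‑2‑yl]oxy}silane | C=C1CCC(C)(C)[C@@H]2C=C(C)[C@H](O[Si](C)(C)C(C)(C)C)C[C@H]12 | intermediate
10 | (2R,4aR,8aS)‑3,5,5‑trimethyl‑8‑methylidene‑1,2,4a,5,6,7,8,8a‑octahydronaphthalen‑2‑ol | C=C1CCC(C)(C)[C@@H]2C=C(C)[C@H](O)C[C@H]12 | intermediate
11 | (2E,6E)‑3,7,11‑trimethyldodeca‑2,6,10‑trien‑1‑yl acetate (farnesyl acetate) | CC(C)=CCC/C(C)=C/CC/C(C)=C/COC(C)=O | starting material
12 | (2E,6S,7S,10S)‑6,7:10,11‑diepoxy‑3,7,11‑trimethyldodec‑2‑en‑1‑yl acetate | CC1(C)O[C@H]1CC[C@]1(C)O[C@H]1CC/C(C)=C/COC(C)=O | intermediate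
13 | (2E,6S,7S,10S)‑6,7:10,11‑diepoxy‑3,7,11‑trimethyldodec‑2‑en‑1‑ol | CC1(C)O[C@H]1CC[C@]1(C)O[C@H]1CC/C(C)=C/CO | intermediate
14 | (2E,6S,7S,10S)‑6,7:10,11‑diepoxy‑3,7,11‑trimethyldodec‑2‑en‑1‑yl methanesulfonate | CC1(C)O[C@H]1CC[C@]1(C)O[C@H]1CC/C(C)=C/COS(C)(=O)=O | intermediate (not isolated)
15 | (2E,6S,7S,10S)‑1‑bromo‑6,7:10,11‑diepoxy‑3,7,11‑trimethyldodec‑2‑ene | CC1(C)O[C@H]1CC[C@]1(C)O[C@H]1CC/C(C)=C/CBr | intermediate
16 | tert‑butyl (4E,8S,9S,12S)‑8,9:12,13‑diepoxy‑5,9,13‑trimethyltetradec‑4‑enoate | CC1(C)O[C@H]1CC[C@]1(C)O[C@H]1CC/C(C)=C/CCC(=O)OC(C)(C)C | intermediate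
17 | 3‑O‑trimethylsilyl ether of lactone 18 | O=C1CC[C@H]2[C@]3(C)CC[C@H](O[Si](C)(C)C)C(C)(C)O[C@H]3CC[C@]2(C)O1 | intermediate (not isolated)
18 | 3‑[(3S,5aS,6S,7S,9aS)‑3,7‑dihydroxy‑2,2,5a,7‑tetramethyldecahydro‑1‑benzoxepin‑6‑yl]propanoic acid 7‑lactone (trans‑fused oxepane/cyclohexane/δ‑lactone) | O=C1CC[C@H]2[C@]3(C)CC[C@H](O)C(C)(C)O[C@H]3CC[C@]2(C)O1 | intermediate
19 | potassium 3‑[(3S,5aS,6S,7S,9aS)‑3,7‑dihydroxy‑2,2,5a,7‑tetramethyldecahydro‑1‑benzoxepin‑6‑yl]propanoate | [K+].[O-]C(=O)CC[C@H]1[C@]2(C)CC[C@H](O)C(C)(C)O[C@H]2CC[C@]1(C)O | intermediate (not isolated)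
20 | triethylsilyl ester of acid 21 | CC[Si](CC)(CC)OC(=O)CC[C@H]1[C@]2(C)CC[C@H](O[Si](CC)(CC)CC)C(C)(C)O[C@H]2CC[C@]1(C)O[Si](CC)(CC)CC | intermediate (not isolated)
21 | 3‑[(3S,5aS,6S,7S,9aS)‑2,2,5a,7‑tetramethyl‑3,7‑bis(triethylsilyloxy)decahydro‑1‑benzoxepin‑6‑yl]propanoic acid | OC(=O)CC[C@H]1[C@]2(C)CC[C@H](O[Si](CC)(CC)CC)C(C)(C)O[C@H]2CC[C@]1(C)O[Si](CC)(CC)CC | intermediate
22 | (2R,4aR,8aS)‑3,5,5‑trimethyl‑8‑methylidene‑1,2,4a,5,6,7,8,8a‑octahydronaphthalen‑2‑yl 3‑[(3S,5aS,6S,7S,9aS)‑2,2,5a,7‑tetramethyl‑3,7‑bis(triethylsilyloxy)decahydro‑1‑benzoxepin‑6‑yl]propanoate | C=C1CCC(C)(C)[C@@H]2C=C(C)[C@H](OC(=O)CC[C@H]3[C@]4(C)CC[C@H](O[Si](CC)(CC)CC)C(C)(C)O[C@H]4CC[C@]3(C)O[Si](CC)(CC)CC)C[C@H]12 | intermediate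
23 | trimethylsilyl ketene acetal of ester 22 (enol geometry not defined) | C=C1CCC(C)(C)[C@@H]2C=C(C)[C@H](OC(O[Si](C)(C)C)=CC[C@H]3[C@]4(C)CC[C@H](O[Si](CC)(CC)CC)C(C)(C)O[C@H]4CC[C@]3(C)O[Si](CC)(CC)CC)C[C@H]12 | intermediate (not isolated)
24 | trimethylsilyl ester of acid 25 | CC1=CC[C@H]2[C@@H]([C@@H]1C(C[C@H]1[C@]3(C)CC[C@H](O[Si](CC)(CC)CC)C(C)(C)O[C@H]3CC[C@]1(C)O[Si](CC)(CC)CC)C(=O)O[Si](C)(C)C)C(C)(C)CCC2=C | intermediate (not isolated)
25 | 2‑[(1R,4aS,8aS)‑2,8,8‑trimethyl‑5‑methylidene‑1,4,4a,5,6,7,8,8a‑octahydronaphthalen‑1‑yl]‑3‑[(3S,5aS,6S,7S,9aS)‑2,2,5a,7‑tetramethyl‑3,7‑bis(triethylsilyloxy)decahydro‑1‑benzoxepin‑6‑yl]propanoic acid (both epimers at C2 of the acid; bridge on the ring face opposite to H‑1, H‑4a and H‑8a) | CC1=CC[C@H]2[C@@H]([C@@H]1C(C[C@H]1[C@]3(C)CC[C@H](O[Si](CC)(CC)CC)C(C)(C)O[C@H]3CC[C@]1(C)O[Si](CC)(CC)CC)C(=O)O)C(C)(C)CCC2=C | intermediate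
26 | 2‑thioxopyridin‑1(2H)‑yl ester of acid 25 | CC1=CC[C@H]2[C@@H]([C@@H]1C(C[C@H]1[C@]3(C)CC[C@H](O[Si](CC)(CC)CC)C(C)(C)O[C@H]3CC[C@]1(C)O[Si](CC)(CC)CC)C(=O)ON1C=CC=CC1=S)C(C)(C)CCC2=C | intermediate (not isolated)
27 | (3S,5aS,6S,7S,9aS)‑2,2,5a,7‑tetramethyl‑6‑{2‑[(1S,4aS,8aS)‑2,8,8‑trimethyl‑5‑methylidene‑1,4,4a,5,6,7,8,8a‑octahydronaphthalen‑1‑yl]ethyl}‑3,7‑bis(triethylsilyloxy)decahydro‑1‑benzoxepine | CC1=CC[C@H]2[C@@H]([C@@H]1CC[C@H]1[C@]3(C)CC[C@H](O[Si](CC)(CC)CC)C(C)(C)O[C@H]3CC[C@]1(C)O[Si](CC)(CC)CC)C(C)(C)CCC2=C | intermediate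
28 | acetoxymercuriomethyl carbinol from 27 (HgOAc on the former methylene carbon, hydroxyl at C5 as in 29) | CC1=CC[C@H]2[C@@H]([C@@H]1CC[C@H]1[C@]3(C)CC[C@H](O[Si](CC)(CC)CC)C(C)(C)O[C@H]3CC[C@]1(C)O[Si](CC)(CC)CC)C(C)(C)CC[C@]2(C[Hg]OC(C)=O)O | intermediate (not isolated)
29 | 3,7‑bis(triethylsilyl) ether of the target | CC1=CC[C@H]2[C@@H]([C@@H]1CC[C@H]1[C@]3(C)CC[C@H](O[Si](CC)(CC)CC)C(C)(C)O[C@H]3CC[C@]1(C)O[Si](CC)(CC)CC)C(C)(C)CC[C@]2(C)O | intermediate
30 | (3S,5aS,6S,7S,9aS)‑6‑{2‑[(1S,4aS,5S,8aR)‑5‑hydroxy‑2,5,8,8‑tetramethyl‑1,4,4a,5,6,7,8,8a‑octahydronaphthalen‑1‑yl]ethyl}‑2,2,5a,7‑tetramethyldecahydro‑1‑benzoxepine‑3,7‑diol | CC1=CC[C@H]2[C@@H]([C@@H]1CC[C@H]1[C@]3(C)CC[C@H](O)C(C)(C)O[C@H]3CC[C@]1(C)O)C(C)(C)CC[C@]2(C)O | target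

**Step count and risks**

Total steps: 19. Longest linear sequence: 13 steps (steps 1–8, then 15–19).

Steps most likely to fail:

Step 16. The sigmatropic shift has to form the bond on the ring face flanked by the axial C4a–C5 bond, so it may be slow enough for the ketene acetal to decay (C‑silylation, elimination) before it rearranges. The fallback replaces the tethered shift by a carbamate‑directed syn‑SN2′ organocopper substitution. It sets out from 10 and 21 and comes back at 27. Alcohol 10 and phenyl isocyanate would give the N‑phenylcarbamate F1. Acid 21 would be converted by iododecarboxylation (PhI(OAc)2, I2, hν) into the primary iodide F2. Iodine–lithium exchange on F2 (t‑BuLi, Et2O, −78 °C) would give the alkyllithium. This would be added to the lithium salt of F1 (MeLi, THF, −78 °C) that has been mixed with CuI. On warming, the copper‑bound alkyl group should be delivered from the carbamate oxygen to the alkene carbon on the same face, with loss of the carbamate, to give 27 directly.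

Step 6. Facial discrimination by the catalyst may be poor, or an uncatalysed or stepwise (Mukaiyama–Michael type) pathway of the silyl dienol ether may compete, which would erode enantiomeric or diastereomeric purity. The fallback gives up catalyst control and resolves later. It sets out from 6 and comes back at 10. Vinyl Grignard addition and simple warming in toluene would give the racemic cis‑fused ketone F3. Methylenation as in step 7 would give the racemic methylene silyl ether F4, and fluoride would give the racemic allylic alcohol F5. Lipase from Burkholderia cepacia with vinyl acetate in hexane is expected to acylate the (R)‑carbinol enantiomer to the acetate F6 and leave the enantiomeric alcohol F7. After separation, K2CO3 in MeOH would convert F6 into 10.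

Step 13. Proton loss from the tertiary cation, or early loss of the tert‑butyl group, may outrun capture by the ester carbonyl, so the cascade may stop at a bicyclic olefin. The fallback makes the lactone C–O bond in a separate acid‑catalysed step. It sets out from 16 and comes back at 18. The Lewis‑acid cyclisation would be run only as far as the bicyclic hydroxy olefin ester F8 (exocyclic isomer drawn; ring‑alkene isomers converge). CF3SO3H (cat.) in CH2Cl2 would then cleave the tert‑butyl ester and add the acid across the alkene in the Markovnikov sense under thermodynamic control to give the trans‑fused lactone 18.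

Further compounds

F1 | step 16 | (2R,4aR,8aS)‑3,5,5‑trimethyl‑8‑methylidene‑1,2,4a,5,6,7,8,8a‑octahydronaphthalen‑2‑yl N‑phenylcarbamate | C=C1CCC(C)(C)[C@@H]2C=C(C)[C@H](OC(=O)Nc3ccccc3)C[C@H]12
F2 | step 16 | (3S,5aS,6S,7S,9aS)‑6‑(2‑iodoethyl)‑2,2,5a,7‑tetramethyl‑3,7‑bis(triethylsilyloxy)decahydro‑1‑benzoxepine | ICC[C@H]1[C@]2(C)CC[C@H](O[Si](CC)(CC)CC)C(C)(C)O[C@H]2CC[C@]1(C)O[Si](CC)(CC)CC
F3 | step 6 | racemic 7‑[tert‑butyl(dimethyl)silyl]oxy‑4,4,6‑trimethyl‑3,4,4a,7,8,8a‑hexahydronaphthalen‑1(2H)‑one, relative configuration (4aR*,7R*,8aS*), one enantiomer drawn | O=C1CCC(C)(C)[C@@H]2C=C(C)[C@H](O[Si](C)(C)C(C)(C)C)C[C@H]12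
F4 | step 6 | racemic tert‑butyl(dimethyl)silyl ether of F5, relative configuration (2R*,4aR*,8aS*), one enantiomer drawn | C=C1CCC(C)(C)[C@@H]2C=C(C)[C@H](O[Si](C)(C)C(C)(C)C)C[C@H]12
F5 | step 6 | racemic 3,5,5‑trimethyl‑8‑methylidene‑1,2,4a,5,6,7,8,8a‑octahydronaphthalen‑2‑ol, relative configuration (2R*,4aR*,8aS*), one enantiomer drawn | C=C1CCC(C)(C)[C@@H]2C=C(C)[C@H](O)C[C@H]12
F6 | step 6 | (2R,4aR,8aS)‑3,5,5‑trimethyl‑8‑methylidene‑1,2,4a,5,6,7,8,8a‑octahydronaphthalen‑2‑yl acetate | C=C1CCC(C)(C)[C@@H]2C=C(C)[C@H](OC(C)=O)C[C@H]12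
F7 | step 6 | (2S,4aS,8aR)‑3,5,5‑trimethyl‑8‑methylidene‑1,2,4a,5,6,7,8,8a‑octahydronaphthalen‑2‑ol | C=C1CCC(C)(C)[C@H]2C=C(C)[C@@H](O)C[C@@H]12
F8 | step 13 | tert‑butyl 3‑[(3S,5aS,6R,9aS)‑3‑hydroxy‑2,2,5a‑trimethyl‑7‑methylidenedecahydro‑1‑benzoxepin‑6‑yl]propanoate | CC(C)(C)OC(=O)CC[C@H]1[C@]2(C)CC[C@H](O)C(C)(C)O[C@H]2CCC1=C
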